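The long arm (C1′, the benzylic CH2, to C8′) is cut at two bonds around its C2′=C3′ alkene: C1′–C2′ and C3′–CH3. This (E)-trisubstituted alkene on the 4-methoxybenzoate ring has methyl on C3′ and the ring CH2 on C2′, which is the pattern that syn methylalumination of a terminal alkyne followed by benzylation at the aluminium-bearing carbon produces. The key step thus unites, in one flask, trimethylaluminium, an (R)-propargylic silyl ether that already holds C4′ and the prenyl tail, and a benzylic chloride whose ring carries the silylated short arm. The C4′ stereocentre is set earlier by asymmetric transfer hydrogenation of an ynone.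

Key step: step 14

Remark: C4′ (R) is the only stereocentre and both arm alkenes are E; the two benzylic positions of the arene are told apart by tying the phenol and one CH2OH into a cyclic ketal.

Step 1
Reactants: 1 methyl 4-hydroxybenzoate
Product: 2 methyl 4-hydroxy-3,5-bis(hydroxymethyl)benzoate
Conditions: 37% aq. CH2O (6 equiv), NaOH (1.1 equiv), H2O, 50 °C; then AcOH to pH 6
Reagents that add atoms: formaldehyde, C=O
Why: Lederer–Manasse hydroxymethylation: the phenoxide of 1 attacks formaldehyde through its two free ortho carbons (para is blocked by the ester), and the phenoxide charge slows saponification of the para ester under these mild conditions.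

Step 2
Reactants: 2 methyl 4-hydroxy-3,5-bis(hydroxymethyl)benzoate
Product: 3 methyl 8-(hydroxymethyl)-2,2-dimethyl-4H-1,3-benzodioxine-6-carboxylate
Conditions: 2,2-dimethoxypropane, TsOH·H2O (cat.), acetone, rt
Reagents that add atoms: 2,2-dimethoxypropane, COC(C)(C)OC
Why: Acid-catalysed ketal exchange closes a six-membered 1,3-benzodioxine between the phenol and one of the two equivalent ortho CH2OH groups, which is the only cyclic ketal the triol can form and leaves exactly one benzylic alcohol free.

Step 3
Reactants: 3 methyl 8-(hydroxymethyl)-2,2-dimethyl-4H-1,3-benzodioxine-6-carboxylate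
Product: 4 methyl 8-(chloromethyl)-2,2-dimethyl-4H-1,3-benzodioxine-6-carboxylate
Conditions: SOCl2, pyridine, CH2Cl2, 0 °C
Reagents that add atoms: thionyl chloride, O=S(Cl)Cl
Why: Deoxychlorination of a benzylic alcohol through its chlorosulfite, with pyridine taking up the HCl so that the ketal and the ester are not attacked.

Step 4
Reactants: 5 propargyl alcohol
Product: 6 tert-butyl(diphenyl)(prop-2-yn-1-yloxy)silane
Conditions: TBDPSCl, imidazole, CH2Cl2, 0 °C to rt
Reagents that add atoms: tert-butyl(chloro)diphenylsilane, CC(C)(C)[Si](Cl)(c1ccccc1)c1ccccc1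
Why: Imidazole-promoted silylation of a primary alcohol; TBDPS is chosen because it withstands the acidic ketal cleavage of step 6.

Step 5
Reactants: 4 methyl 8-(chloromethyl)-2,2-dimethyl-4H-1,3-benzodioxine-6-carboxylate; 6 tert-butyl(diphenyl)(prop-2-yn-1-yloxy)silane; 7 trimethylaluminium
Product: 9 methyl 8-[(E)-4-(tert-butyldiphenylsilyloxy)-3-methylbut-2-en-1-yl]-2,2-dimethyl-4H-1,3-benzodioxine-6-carboxylate, via short-arm alkenylalane 8 (not isolated)
Conditions: 6 (1.3 equiv), AlMe3 (2.6 equiv), Cp2ZrCl2 (0.25 equiv), ClCH2CH2Cl, 0 °C to rt; volatiles removed in vacuo; then 4, zerovalent nickel from NiCl2(PPh3)2 (5 mol %) and n-BuLi (10 mol %), THF, 0 °C to rt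
Reagents that add atoms: none
Why: Negishi zirconium-catalysed methylalumination adds methyl and aluminium syn across the terminal alkyne (methyl to the internal carbon), and nickel-catalysed cross-coupling of the resulting (E)-alkenylalane with the benzylic chloride proceeds with retention, so the short arm should form as the E isomer.

Step 6
Reactants: 9 methyl 8-[(E)-4-(tert-butyldiphenylsilyloxy)-3-methylbut-2-en-1-yl]-2,2-dimethyl-4H-1,3-benzodioxine-6-carboxylate
Product: 10 methyl 3-[(E)-4-(tert-butyldiphenylsilyloxy)-3-methylbut-2-en-1-yl]-4-hydroxy-5-(hydroxymethyl)benzoate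
Conditions: TsOH·H2O (10 mol %), MeOH, rt
Reagents that add atoms: none
Why: Acid-catalysed transketalisation to methanol cleaves the aryl alkyl ketal (the para-ester phenol is a good leaving group), while the TBDPS ether, the methyl ester and the trisubstituted alkene are stable to catalytic TsOH at room temperature.

Step 7
Reactants: 10 methyl 3-[(E)-4-(tert-butyldiphenylsilyloxy)-3-methylbut-2-en-1-yl]-4-hydroxy-5-(hydroxymethyl)benzoate
Product: 11 methyl 3-[(E)-4-(tert-butyldiphenylsilyloxy)-3-methylbut-2-en-1-yl]-5-(hydroxymethyl)-4-methoxybenzoate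
Conditions: MeI, K2CO3, acetone, rt
Reagents that add atoms: iodomethane, CI
Why: Williamson ether synthesis: K2CO3 deprotonates only the phenol, which the para ester makes acidic, so iodomethane methylates the phenolic oxygen and not the benzylic alcohol.

Step 8
Reactants: 11 methyl 3-[(E)-4-(tert-butyldiphenylsilyloxy)-3-methylbut-2-en-1-yl]-5-(hydroxymethyl)-4-methoxybenzoate
Product: 12 methyl 3-[(E)-4-(tert-butyldiphenylsilyloxy)-3-methylbut-2-en-1-yl]-5-(chloromethyl)-4-methoxybenzoate
Conditions: SOCl2, pyridine, CH2Cl2, 0 °C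
Reagents that add atoms: thionyl chloride, O=S(Cl)Cl
Why: Deoxychlorination of the benzylic alcohol through its chlorosulfite as in step 3; the pyridine-buffered conditions spare the silyl ether and the alkene.

Step 9
Reactants: 13 4-methylpent-3-enoic acid
Product: 15 N-methoxy-N,4-dimethylpent-3-enamide, via acyl imidazolide 14 (not isolated)
Conditions: CDI, CH2Cl2, rt; then MeNHOMe·HCl, rt
Reagents that add atoms: N,O-dimethylhydroxylamine hydrochloride, CNOC.Cl; 1,1′-carbonyldiimidazole, O=C(n1ccnc1)n1ccnc1 (its imidazolyl group stays only in 14)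
Why: Amide formation through an acyl imidazolide: CDI activates the acid without added base, which avoids migration of the β,γ double bond, and the amine hydrochloride then gives the Weinreb amide.

Step 10
Reactants: 15 N-methoxy-N,4-dimethylpent-3-enamide; 16 trimethylsilylacetylene
Product: 18 6-methyl-1-(trimethylsilyl)hept-5-en-1-yn-3-one, via lithium (trimethylsilyl)acetylide 17 (not isolated)
Conditions: 16, n-BuLi, THF, −78 °C; then 15, −78 to −20 °C; inverse quench into cold 1 M HCl
Reagents that add atoms: none
Why: Weinreb ketone synthesis: the acetylide adds once because the chelated tetrahedral adduct persists until the quench, and the acidic inverse quench protonates the released amine so that it can neither add to the ynone nor move the skipped double bond into conjugation.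

Step 11
Reactants: 18 6-methyl-1-(trimethylsilyl)hept-5-en-1-yn-3-one
Product: 19 (R)-6-methyl-1-(trimethylsilyl)hept-5-en-1-yn-3-ol
Conditions: Ru[(R,R)-TsNCHPhCHPhNH](p-cymene) (1 mol %), i-PrOH, rt
Reagents that add atoms: none
Why: Noyori asymmetric transfer hydrogenation of an alkynyl ketone: the (R,R)-configured ruthenium amido complex passes hydride and proton from 2-propanol to one carbonyl face, with the alkynyl group taking the place an aryl group takes in aryl ketones, which should give the (R)-propargylic alcohol, and the base-free conditions keep the β,γ double bond in place.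

Step 12
Reactants: 19 (R)-6-methyl-1-(trimethylsilyl)hept-5-en-1-yn-3-ol
Product: 20 (R)-tert-butyldimethyl{[6-methyl-1-(trimethylsilyl)hept-5-en-1-yn-3-yl]oxy}silane
Conditions: TBSCl, imidazole, DMF, rt
Reagents that add atoms: tert-butyl(chloro)dimethylsilane, CC(C)(C)[Si](C)(C)Cl
Why: Imidazole-promoted silylation of the secondary alcohol; no bond to the stereocentre is made or broken.

Step 13
Reactants: 20 (R)-tert-butyldimethyl{[6-methyl-1-(trimethylsilyl)hept-5-en-1-yn-3-yl]oxy}silane
Product: 21 (R)-3-(tert-butyldimethylsilyloxy)-6-methylhept-5-en-1-yne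
Conditions: K2CO3 (0.2 equiv), MeOH, rt
Reagents that add atoms: none
Why: Base-catalysed methanolysis (protodesilylation) of the alkynyl C–Si bond, which is far more labile than the TBS ether under these conditions.

Step 14
Reactants: 7 trimethylaluminium; 12 methyl 3-[(E)-4-(tert-butyldiphenylsilyloxy)-3-methylbut-2-en-1-yl]-5-(chloromethyl)-4-methoxybenzoate; 21 (R)-3-(tert-butyldimethylsilyloxy)-6-methylhept-5-en-1-yne
Product: 23 methyl 3-[(2E,4R)-4-(tert-butyldimethylsilyloxy)-3,7-dimethylocta-2,6-dien-1-yl]-5-[(E)-4-(tert-butyldiphenylsilyloxy)-3-methylbut-2-en-1-yl]-4-methoxybenzoate, via long-arm alkenylalane 22 (not isolated)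
Conditions: 21 (1.3 equiv), AlMe3 (2.6 equiv), Cp2ZrCl2 (0.3 equiv), ClCH2CH2Cl, 0 °C to rt; volatiles removed in vacuo; then 12 (1.0 equiv), zerovalent nickel from NiCl2(PPh3)2 (5 mol %) and n-BuLi (10 mol %), THF, 0 °C to rt
Reagents that add atoms: none
Why: Zirconocene-assisted syn methylalumination of the terminal alkyne of 21 delivers methyl to the internal carbon (C3′) and aluminium to the terminal carbon (C2′), so alane 22 forms as the E isomer; zerovalent nickel then inserts into the benzylic C–Cl bond of 12, the alkenyl group passes from aluminium to nickel, and reductive elimination forms C1′–C2′ with retention of the alkene geometry. The closest known reaction type is the Negishi carboalumination of terminal alkynes combined with the nickel-catalysed coupling of alkenylalanes with benzylic chlorides, as used to attach polyprenyl chains to chloromethylated quinones and arenes. No ring is closed and no stereocentre is created: C4′ comes in with 21, and although it sits next to C3′ no bond to it is made or broken, so its R configuration should be preserved. The step needs regio- and syn-selectivity in the carbometalation, which the terminal alkyne (metal to the unhindered carbon) and the concerted four-centre addition secure, while the bulky, weakly coordinating TBS ether keeps the propargylic oxygen from directing the addition. Chemoselectivity in the coupling (alkenyl instead of methyl transfer, no attack on the ester) is secured by stripping excess AlMe3 in vacuo before the chloride is added and by working in THF at or below room temperature. The trisubstituted alkenes of both partners, both silyl ethers and the aryl methyl ether are inert to either metal.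

Step 15
Reactants: 23 methyl 3-[(2E,4R)-4-(tert-butyldimethylsilyloxy)-3,7-dimethylocta-2,6-dien-1-yl]-5-[(E)-4-(tert-butyldiphenylsilyloxy)-3-methylbut-2-en-1-yl]-4-methoxybenzoate
Product: 24 methyl 3-[(2E,4R)-4-hydroxy-3,7-dimethylocta-2,6-dien-1-yl]-5-[(E)-4-hydroxy-3-methylbut-2-en-1-yl]-4-methoxybenzoate
Conditions: TBAF (3 equiv), THF, 0 °C to rt
Reagents that add atoms: none
Why: Fluoride-mediated desilylation: the strong Si–F bond drives cleavage of both the TBDPS and the TBS ether, and the ester, the alkenes and the stereocentre are not affected.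

Step 16
Reactants: 24 methyl 3-[(2E,4R)-4-hydroxy-3,7-dimethylocta-2,6-dien-1-yl]-5-[(E)-4-hydroxy-3-methylbut-2-en-1-yl]-4-methoxybenzoate
Product: 25 3-[(2E,4R)-4-hydroxy-3,7-dimethylocta-2,6-dien-1-yl]-5-[(E)-4-hydroxy-3-methylbut-2-en-1-yl]-4-methoxybenzoic acid
Conditions: LiOH·H2O (5 equiv), THF/MeOH/H2O, rt to 40 °C; then 1 M HCl to pH 4, 0 °C
Reagents that add atoms: lithium hydroxide, [Li+].[OH-]
Why: Saponification of the methyl ester (addition–elimination at the acyl carbon) followed by mild acidification; the molecule has no base-sensitive stereocentre and the allylic alcohols tolerate pH 4 at 0 °C.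

Compound list

1 | methyl 4-hydroxybenzoate | COC(=O)c1ccc(O)cc1 | starting material
2 | methyl 4-hydroxy-3,5-bis(hydroxymethyl)benzoate | COC(=O)c1cc(CO)c(O)c(CO)c1 | intermediate
3 | methyl 8-(hydroxymethyl)-2,2-dimethyl-4H-1,3-benzodioxine-6-carboxylate | COC(=O)c1cc(CO)c2OC(C)(C)OCc2c1 | intermediate
4 | methyl 8-(chloromethyl)-2,2-dimethyl-4H-1,3-benzodioxine-6-carboxylate | COC(=O)c1cc(CCl)c2OC(C)(C)OCc2c1 | intermediate
5 | propargyl alcohol | C#CCO | starting material
6 | tert-butyl(diphenyl)(prop-2-yn-1-yloxy)silane | C#CCO[Si](c1ccccc1)(c1ccccc1)C(C)(C)C | intermediate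
7 | trimethylaluminium | C[Al](C)C | starting material
8 | [(E)-3-(tert-butyldiphenylsilyloxy)-2-methylprop-1-en-1-yl]dimethylalane | C[Al](C)/C=C(\C)CO[Si](c1ccccc1)(c1ccccc1)C(C)(C)C | intermediate (not isolated)
9 | methyl 8-[(E)-4-(tert-butyldiphenylsilyloxy)-3-methylbut-2-en-1-yl]-2,2-dimethyl-4H-1,3-benzodioxine-6-carboxylate | COC(=O)c1cc(C/C=C(\C)CO[Si](c3ccccc3)(c3ccccc3)C(C)(C)C)c2OC(C)(C)OCc2c1 | intermediate
10 | methyl 3-[(E)-4-(tert-butyldiphenylsilyloxy)-3-methylbut-2-en-1-yl]-4-hydroxy-5-(hydroxymethyl)benzoate | COC(=O)c1cc(CO)c(O)c(C/C=C(\C)CO[Si](c2ccccc2)(c2ccccc2)C(C)(C)C)c1 | intermediate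
11 | methyl 3-[(E)-4-(tert-butyldiphenylsilyloxy)-3-methylbut-2-en-1-yl]-5-(hydroxymethyl)-4-methoxybenzoate | COC(=O)c1cc(CO)c(OC)c(C/C=C(\C)CO[Si](c2ccccc2)(c2ccccc2)C(C)(C)C)c1 | intermediate
12 | methyl 3-[(E)-4-(tert-butyldiphenylsilyloxy)-3-methylbut-2-en-1-yl]-5-(chloromethyl)-4-methoxybenzoate | COC(=O)c1cc(CCl)c(OC)c(C/C=C(\C)CO[Si](c2ccccc2)(c2ccccc2)C(C)(C)C)c1 | intermediate
13 | 4-methylpent-3-enoic acid | CC(C)=CCC(=O)O | starting material
14 | 1-(4-methylpent-3-enoyl)imidazole | CC(C)=CCC(=O)n1ccnc1 | intermediate (not isolated)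
15 | N-methoxy-N,4-dimethylpent-3-enamide | CC(C)=CCC(=O)N(C)OC | intermediate
16 | trimethylsilylacetylene | C#C[Si](C)(C)C | starting material
17 | lithium (trimethylsilyl)acetylide | [Li]C#C[Si](C)(C)C | intermediate (not isolated)
18 | 6-methyl-1-(trimethylsilyl)hept-5-en-1-yn-3-one | CC(C)=CCC(=O)C#C[Si](C)(C)C | intermediate
19 | (R)-6-methyl-1-(trimethylsilyl)hept-5-en-1-yn-3-ol | C[Si](C)(C)C#C[C@H](O)CC=C(C)C | intermediate
20 | (R)-tert-butyldimethyl{[6-methyl-1-(trimethylsilyl)hept-5-en-1-yn-3-yl]oxy}silane | C[Si](C)(C)C#C[C@H](O[Si](C)(C)C(C)(C)C)CC=C(C)C | intermediate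
21 | (R)-3-(tert-butyldimethylsilyloxy)-6-methylhept-5-en-1-yne | C#C[C@H](O[Si](C)(C)C(C)(C)C)CC=C(C)C | intermediate
22 | [(1E,3R)-3-(tert-butyldimethylsilyloxy)-2,6-dimethylhepta-1,5-dien-1-yl]dimethylalane | C[Al](C)/C=C(\C)[C@H](O[Si](C)(C)C(C)(C)C)CC=C(C)C | intermediate (not isolated)
23 | methyl 3-[(2E,4R)-4-(tert-butyldimethylsilyloxy)-3,7-dimethylocta-2,6-dien-1-yl]-5-[(E)-4-(tert-butyldiphenylsilyloxy)-3-methylbut-2-en-1-yl]-4-methoxybenzoate | COC(=O)c1cc(C/C=C(\C)CO[Si](c2ccccc2)(c2ccccc2)C(C)(C)C)c(OC)c(C/C=C(\C)[C@H](O[Si](C)(C)C(C)(C)C)CC=C(C)C)c1 | intermediate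
24 | methyl 3-[(2E,4R)-4-hydroxy-3,7-dimethylocta-2,6-dien-1-yl]-5-[(E)-4-hydroxy-3-methylbut-2-en-1-yl]-4-methoxybenzoate | COC(=O)c1cc(C/C=C(\C)CO)c(OC)c(C/C=C(\C)[C@H](O)CC=C(C)C)c1 | intermediate
25 | 3-[(2E,4R)-4-hydroxy-3,7-dimethylocta-2,6-dien-1-yl]-5-[(E)-4-hydroxy-3-methylbut-2-en-1-yl]-4-methoxybenzoic acid | COc1c(C/C=C(\C)CO)cc(C(=O)O)cc1C/C=C(\C)[C@H](O)CC=C(C)C | target

Total step count: 16 steps.
Longest linear sequence: 10 steps (steps 1, 2, 3, 5, 6, 7, 8, 14, 15 and 16, from methyl 4-hydroxybenzoate). The alkyne branch (steps 9 to 13) joins at step 14.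

Steps most likely to fail

Step 14. The branched propargylic silyl ether may slow the methylalumination so that it stalls or loses regiocontrol. Remaining methylaluminium species may transfer methyl to the benzylic carbon or attack the ester. Transfer of the hindered alkenyl group to nickel may be slow enough for homocoupling of the benzylic chloride to take over. The fallback separates the two events and reverses the polarity of the coupling; it sets out from 21 (through alane 22) and from 12 and returns at 23. Alane 22 is quenched with I2 in THF at −30 °C to the vinyl iodide (R,E)-tert-butyl[(1-iodo-2,6-dimethylhepta-1,5-dien-3-yl)oxy]dimethylsilane F1. Chloride 12 is treated with zinc dust and LiCl in THF at rt to give the benzylic zinc reagent {[2-methoxy-5-(methoxycarbonyl)-3-[(E)-4-(tert-butyldiphenylsilyloxy)-3-methylbut-2-en-1-yl]phenyl]methyl}zinc chloride F2, a reagent type that tolerates esters. Negishi coupling of F1 with F2 under Pd(PPh3)4 (5 mol %) in THF at rt to 40 °C should give 23 with retention of the E geometry.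

Step 5. Coordination of the propargylic ether oxygen to aluminium may erode the regioselectivity of the methylalumination. The chloroalane formed during the coupling may open the cyclic ketal as a Lewis acid. Reductive homocoupling of the benzylic chloride may compete. The fallback sets out from 5 and 4 and returns at 9. Propargyl alcohol 5 is carboaluminated as its aluminium alkoxide (AlMe3 3 equiv, Cp2ZrCl2, CH2Cl2, rt) to dimethyl{(E)-3-[(dimethylalumanyl)oxy]-2-methylprop-1-en-1-yl}alane F3. This is iodinated in the same flask (I2, THF, −30 °C) to (E)-3-iodo-2-methylprop-2-en-1-ol F4. Silylation (TBDPSCl, imidazole, CH2Cl2) gives tert-butyl{[(E)-3-iodo-2-methylprop-2-en-1-yl]oxy}diphenylsilane F5. Chloride 4 is converted with zinc dust and LiCl in THF into {[6-(methoxycarbonyl)-2,2-dimethyl-4H-1,3-benzodioxin-8-yl]methyl}zinc chloride F6. Negishi coupling of F5 with F6 under Pd(PPh3)4 in THF should give 9 without any aluminium Lewis acid in the presence of the ketal.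

Step 11. The skipped C5=C6 double bond may migrate into conjugation with the ynone during the hydrogen transfer (or already in the work-up of step 10). Enantiofacial discrimination may be incomplete because both carbonyl substituents are unbranched at the positions next to the carbonyl. The fallback sets the stereocentre by epoxidation instead of ketone reduction; it sets out from 5 and returns at 21.
- Propargyl alcohol 5 is C-alkylated at the alkyne terminus with 1-bromo-3-methylbut-2-ene (copper iodide (CuI), K2CO3, NaI, DMF, rt) to 6-methylhept-5-en-2-yn-1-ol F7.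
- LiAlH4 in THF reduces the propargylic alcohol to (E)-6-methylhepta-2,5-dien-1-ol F8.
- Sharpless asymmetric epoxidation (Ti(OiPr)4, D-(−)-diethyl tartrate, t-BuOOH, 4 Å molecular sieves, CH2Cl2, −20 °C) acts only on the allylic alcohol alkene and should give [(2R,3R)-3-(3-methylbut-2-en-1-yl)oxiran-2-yl]methanol F9.
- Appel chlorination (PPh3, CCl4, NaHCO3, reflux) gives (2S,3R)-2-(chloromethyl)-3-(3-methylbut-2-en-1-yl)oxirane F10.
- n-BuLi (3 equiv) in THF at −78 °C opens the epoxide by double elimination, with the C3–O bond kept, to (R)-6-methylhept-5-en-1-yn-3-ol F11.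
- Silylation (TBSCl, imidazole, DMF) gives 21.

Further compounds
F1 | step 14 | (R,E)-tert-butyl[(1-iodo-2,6-dimethylhepta-1,5-dien-3-yl)oxy]dimethylsilane | I/C=C(\C)[C@H](O[Si](C)(C)C(C)(C)C)CC=C(C)C
F2 | step 14 | {[2-methoxy-5-(methoxycarbonyl)-3-[(E)-4-(tert-butyldiphenylsilyloxy)-3-methylbut-2-en-1-yl]phenyl]methyl}zinc chloride | COC(=O)c1cc(C[Zn]Cl)c(OC)c(C/C=C(\C)CO[Si](c2ccccc2)(c2ccccc2)C(C)(C)C)c1
F3 | step 5 | dimethyl{(E)-3-[(dimethylalumanyl)oxy]-2-methylprop-1-en-1-yl}alane | C[Al](C)/C=C(\C)CO[Al](C)C
F4 | step 5 | (E)-3-iodo-2-methylprop-2-en-1-ol | I/C=C(\C)CO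
F5 | step 5 | tert-butyl{[(E)-3-iodo-2-methylprop-2-en-1-yl]oxy}diphenylsilane | I/C=C(\C)CO[Si](c1ccccc1)(c1ccccc1)C(C)(C)C
F6 | step 5 | {[6-(methoxycarbonyl)-2,2-dimethyl-4H-1,3-benzodioxin-8-yl]methyl}zinc chloride | COC(=O)c1cc(C[Zn]Cl)c2OC(C)(C)OCc2c1
F7 | step 11 | 6-methylhept-5-en-2-yn-1-ol | CC(C)=CCC#CCO
F8 | step 11 | (E)-6-methylhepta-2,5-dien-1-ol | CC(C)=CC/C=C/CO
F9 | step 11 | [(2R,3R)-3-(3-methylbut-2-en-1-yl)oxiran-2-yl]methanol | OC[C@H]1O[C@@H]1CC=C(C)C
F10 | step 11 | (2S,3R)-2-(chloromethyl)-3-(3-methylbut-2-en-1-yl)oxirane | ClC[C@H]1O[C@@H]1CC=C(C)C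
F11 | step 11 | (R)-6-methylhept-5-en-1-yn-3-ol | C#C[C@H](O)CC=C(C)C
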